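(The numbers are invented; the run is a simulation.)

- A ratio is what I followed in dusk, autumn and winter: the rate of making left-handed product over the rate of making right-handed product.

| setting | dusk | autumn | winter |
|---|---|---|---|
| left-handed substrate | 0.24 M | 0.24 M | 0.24 M |
| partner | 0.144 M | 0.144 M | 0.144 M |
| protic impurity | 0.240 M | 0.240 M | 0.240 M |
| free catalyst | 41 mM | 41 mM | 41 mM |
| added ligand | 21 mM | 21 mM | 21 mM |
| right-handed substrate | 0.24 M | 0.24 M | 0.24 M |
| time | 2.5 h | 2.5 h | 2.5 h |
| remark | at 50 °C until 80 min, from then on at 25 °C |  |  |
| temperature |  | 25 °C | 50 °C |

    partner + free catalyst + left-handed substrate → free catalyst + left-handed product (k1 = 120 L² mol⁻² h⁻¹, Ea1 = 41.0 kJ mol⁻¹)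
    partner + free catalyst + right-handed substrate → free catalyst + right-handed product (k2 = 60 L² mol⁻² h⁻¹, Ea2 = 61.0 kJ mol⁻¹)
    free catalyst + added ligand ⇌ idle complex, settled at all times (K3 = 43 L mol⁻¹, ΔH3 = −46.0 kJ mol⁻¹)
    partner + protic impurity → quenched reagent (k4 = 1.9 L mol⁻¹ h⁻¹, Ea4 = 65.0 kJ mol⁻¹)
    partner + free catalyst → spent catalyst (k5 = 0.19 L mol⁻¹ h⁻¹, Ea5 = 57.0 kJ mol⁻¹)
    (constants at 25 °C)

- free catalyst is single-handed; left-handed substrate and right-handed substrate are mirror images of each other, charged as a racemate, each of them at the stated concentration
- all constants are for 25 °C and move with temperature by the activation energies and enthalpies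
- an excess is the difference of the two amounts in percent of their sum
- an excess is below zero if the other one leads

- which flask leads in excess of left-handed product over right-handed product ("all alike" within 1.5 percentage points) (dusk / autumn / winter / all alike)
- excess of left-handed product over right-handed product at the end, dusk
- excess of left-handed product over right-handed product at the end, autumn
- excess of left-handed product over right-handed product at the end, winter

- Both product steps use the same partner and free catalyst, so at the first moment, with equal substrates, that ratio equalled the selectivity factor, the constant of the left-handed step over that of the right-handed step at the flask's temperature, which at 25 °C I reckoned as 2.00.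
- My bench rule took the excess as the factor less one over the factor plus one, which gave autumn 33.3%.
- The right-handed step has an activation energy higher by 20.0 kJ mol⁻¹, so at 50 °C the factor shrank to 1.07, close to the meeting of the two constants at 53 °C, and the rule gave winter 3.45%.
- Dusk started at the same temperature as winter, so I asked whether its partner would be used before the change at 80 min. Quenching by the protic impurity, taken as pseudo-first-order, gave partner a lifetime of 0.288 h, shorter than that time, and the product steps draw on partner as well.
- I therefore gave dusk 3.45% and ranked the flasks with autumn in the lead.
- The rule has a border, since the rate ratio is the factor times left-handed substrate over right-handed substrate, and in autumn that ratio drifts down as the left-handed substrate is used faster.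
- The ratio of partner to both substrates put the ceiling on conversion at 30.0%.
- The forecast named autumn and gave 3.1% for dusk, 29.7% for autumn and 3.1% for winter, with the grounds “Partner is exhausted before cooling, so it matches winter.” Its autumn figure stood below my rule's.
- The simulation gave 3.08% for dusk, 29.9% for autumn and 3.08% for winter, so autumn led. At the end of autumn, 36.3% of left-handed substrate stood against 42.6% of right-handed substrate, which brought the selectivity factor of 2.00 down to a rate ratio of 1.70. A repeat of autumn at 10 °C has a factor of 3.07, for which the rule gives 50.9%, and that flask ended at 47.5%.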